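**Strategy.** Everything rests on disconnecting the C1′–C2′ bond of the cyclohexene ring. The quaternary C1′ and the methine C2′ sit next to each other and next to the C3′=C4′ alkene; if the first side-chain carbon on C1′ is taken at the carboxylic acid level, this is the retron of a [3,3] shift. An Ireland–Claisen ring contraction of a δ-lactone makes that bond, the carbocycle, the ring alkene and both ring stereocentres in one operation from a single carbinol centre. The precursor is (6S)-6-[(Z)-but-2-en-2-yl]-3-methyloxan-2-one. Chain extension to a Z allylic carbonate and palladium-catalysed asymmetric O-allylation of a monosilylated trimethoxyresorcinol later set chromene C2.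

Key step: step 4

Assumption: with the (Z)-carbonate, the (S,S) antipode of the cyclohexanediamine bis(2-diphenylphosphinobenzamide) ligand is taken to give the (R)-ether (usual trend for Z-trisubstituted allyl carbonates); the sense is to be confirmed by correlation, and the mirror-image ligand is used if it proves opposite.

Assumption: (Z)-3-iodobut-2-en-1-ol (17) is bought as a catalogue compound (otherwise one step from but-2-yn-1-ol by hydroalumination–iodination).

Step 1
Reactants: 1 (Z)-2-bromobut-2-ene; 2 methyl 5-chloro-5-oxopentanoate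
Product: 5 methyl (6Z)-6-methyl-5-oxooct-6-enoate, via alkenyllithium 3 (not isolated), via alkenylzinc chloride 4 (not isolated)
Conditions: t-BuLi (2.0 equiv), THF, −78 °C; ZnCl2, −78 → 0 °C; then 2, Pd(PPh3)4 (3 mol %), THF, 0 °C → rt
Reagents that add atoms: none
Why: Bromine–lithium exchange at −78 °C retains the alkene geometry, transmetalation to zinc gives a reagent that tolerates the ester, and the Negishi acylation stops at the ketone, so the Z enone should form without over-addition or any regiochemical question.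

Step 2
Reactants: 5 methyl (6Z)-6-methyl-5-oxooct-6-enoate
Product: 7 (6S)-6-[(2Z)-but-2-en-2-yl]oxan-2-one, via hydroxy ester 6 (not isolated)
Conditions: (R)-Me-CBS oxazaborolidine [(R)-1-methyl-3,3-diphenyltetrahydro-1H,3H-pyrrolo[1,2-c][1,3,2]oxazaborole] (20 mol %), catecholborane (1.5 equiv), PhMe, −78 °C; MeOH quench; then pyridinium p-toluenesulfonate (10 mol %), PhMe, 60 °C
Reagents that add atoms: none
Why: In this Corey–Bakshi–Shibata reduction the α-branched alkenyl group acts as the large substituent and the CH2 chain as the small one, so the (R)-catalyst should deliver hydride to give the (5S)-allylic alcohol, which then closes to the six-membered lactone under mild acid that leaves the allylic C–O bond intact.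

Step 3
Reactants: 7 (6S)-6-[(2Z)-but-2-en-2-yl]oxan-2-one
Product: 9 (3RS,6S)-6-[(2Z)-but-2-en-2-yl]-3-methyloxan-2-one, via lithium enolate 8 (not isolated)
Conditions: LiN(i-Pr)2 (1.05 equiv), THF, −78 °C; MeI, −78 → −40 °C
Reagents that add atoms: iodomethane, CI
Why: α-Alkylation of a lactone enolate is regiochemically unambiguous because only C3 is enolisable, and the C3 epimer ratio is irrelevant because this centre becomes planar in the next step.

Step 4
Reactants: 9 (3RS,6S)-6-[(2Z)-but-2-en-2-yl]-3-methyloxan-2-one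
Product: 13 (1R,2R)-1,2,3-trimethylcyclohex-3-ene-1-carboxylic acid, via lithium enolate 10 (not isolated), via silyl ketene acetal 11 (not isolated), via silyl ester 12 (not isolated)
Conditions: LiN(i-Pr)2 (1.2 equiv), THF, −78 °C; t-BuMe2SiCl, DMPU, −78 °C → rt; solvent switch to PhMe, 110 °C; then 1 M HCl, THF, rt
Reagents that add atoms: none
Why: Deprotonation at C3 and O-silylation give cyclic ketene acetal 11, which on heating should undergo a concerted suprafacial [3,3] shift, an Ireland–Claisen rearrangement in its lactone ring-contraction form (closest known type: 6-alkenyl δ-lactone silyl ketene acetals giving cyclohexenecarboxylic acids). The cyclohexene closes by joining ketene-acetal C3 to the terminal butenyl carbon while the allylic C6–O bond breaks, so the six-membered oxygen ring is exchanged for the six-membered carbocycle inside a six-centre array that the C4–C5 tether forces into a boat (bicyclo[2.2.2]-like); a chair is geometrically impossible. C1′ is controlled by the C6 carbinol centre, because the butenyl group can only reach the ketene-acetal face from which it projects. C2′ is controlled by the Z alkene geometry, which puts the terminal methyl on the inside of the boat and therefore cis to the C1′ methyl and trans to the carboxyl. The step needs O- rather than C-silylation, secured by the ring-locked lactone enolate with the hard silyl chloride in DMPU, and needs the shift to outrun ketene-acetal decomposition, helped by the fully intramolecular pre-organised array. Mild hydrolysis of silyl ester 12 then frees acid 13.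

Step 5
Reactants: 13 (1R,2R)-1,2,3-trimethylcyclohex-3-ene-1-carboxylic acid
Product: 14 [(1R,2R)-1,2,3-trimethylcyclohex-3-en-1-yl]methanol
Conditions: LiAlH4, THF, 0 °C → reflux; then H2O
Reagents that add atoms: none
Why: Hydride reduction of the hindered acid should give the primary alcohol without touching the trisubstituted alkene or either stereocentre.

Step 6
Reactants: 14 [(1R,2R)-1,2,3-trimethylcyclohex-3-en-1-yl]methanol
Product: 15 (1R,2R)-1,2,3-trimethylcyclohex-3-ene-1-carbaldehyde
Conditions: Dess–Martin periodinane, CH2Cl2, rt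
Reagents that add atoms: none
Why: Dess–Martin oxidation of a primary alcohol stops at the aldehyde, which has no α-hydrogen and cannot epimerise.

Step 7
Reactants: 15 (1R,2R)-1,2,3-trimethylcyclohex-3-ene-1-carbaldehyde
Product: 16 (3R,4S)-4-ethenyl-2,3,4-trimethylcyclohex-1-ene
Conditions: Ph3PCH3Br, KOt-Bu, THF, 0 °C → rt
Reagents that add atoms: methyltriphenylphosphonium bromide, C[P+](c1ccccc1)(c1ccccc1)c1ccccc1.[Br-]
Why: Wittig methylenation with the unstabilised ylide is reliable for α-quaternary aldehydes and installs the second chain carbon as a terminal alkene.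

Step 8
Reactants: 16 (3R,4S)-4-ethenyl-2,3,4-trimethylcyclohex-1-ene; 17 (Z)-3-iodobut-2-en-1-ol
Product: 19 (2Z)-3-methyl-5-[(1S,2S)-1,2,3-trimethylcyclohex-3-en-1-yl]pent-2-en-1-ol, via alkylborane 18 (not isolated)
Conditions: 9-BBN-H (1.2 equiv), THF, 0 °C → rt; then 17, PdCl2(dppf) (5 mol %), AsPh3 (10 mol %), Cs2CO3, DMF–H2O, rt
Reagents that add atoms: none
Why: 9-BBN hydroborates the monosubstituted alkene at its terminus far faster than the trisubstituted ring alkene, and the B-alkyl Suzuki–Miyaura coupling transfers the primary alkyl group to the vinyl iodide with retention of the Z geometry.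

Step 9
Reactants: 19 (2Z)-3-methyl-5-[(1S,2S)-1,2,3-trimethylcyclohex-3-en-1-yl]pent-2-en-1-ol
Product: 20 methyl (2Z)-3-methyl-5-[(1S,2S)-1,2,3-trimethylcyclohex-3-en-1-yl]pent-2-en-1-yl carbonate
Conditions: ClCO2Me, pyridine, CH2Cl2, 0 °C
Reagents that add atoms: methyl chloroformate, COC(Cl)=O
Why: Acylation of the primary allylic alcohol gives the carbonate, which ionises readily with zerovalent palladium and releases its own base.

Step 10
Reactants: 21 2,3,4-trimethoxybenzaldehyde
Product: 22 5-bromo-2,3,4-trimethoxybenzaldehyde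
Conditions: NBS, MeCN, rt
Reagents that add atoms: N-bromosuccinimide, O=C1CCC(=O)N1Br
Why: Electrophilic aromatic bromination should go to C5, the only free position that is ortho and para to methoxy groups and meta to the formyl group.

Step 11
Reactants: 22 5-bromo-2,3,4-trimethoxybenzaldehyde
Product: 24 5-bromo-2,3,4-trimethoxyphenol, via aryl formate 23 (not isolated)
Conditions: m-CPBA, CH2Cl2, rt; then K2CO3 (cat.), MeOH, rt
Reagents that add atoms: 3-chloroperoxybenzoic acid, OOC(=O)c1cccc(Cl)c1
Why: Baeyer–Villiger (Dakin-type) oxidation of the electron-rich benzaldehyde proceeds with aryl migration to the formate, which mild methanolysis converts into the phenol.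

Step 12
Reactants: 24 5-bromo-2,3,4-trimethoxyphenol
Product: 25 (5-bromo-2,3,4-trimethoxyphenoxy)triisopropylsilane
Conditions: i-Pr3SiCl, imidazole, DMF, rt
Reagents that add atoms: chlorotriisopropylsilane, CC(C)[Si](Cl)(C(C)C)C(C)C
Why: Standard phenol silylation gives a triisopropylsilyl ether that should survive the organolithium, alkaline peroxide and Lewis acid used later and is removed by fluoride at the end.

Step 13
Reactants: 25 (5-bromo-2,3,4-trimethoxyphenoxy)triisopropylsilane
Product: 28 2,3,4-trimethoxy-5-[(triisopropylsilyl)oxy]phenol, via aryllithium 26 (not isolated), via dimethyl arylboronate 27 (not isolated)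
Conditions: n-BuLi, THF, −78 °C; B(OMe)3, −78 → 0 °C; then AcOH, 30 % H2O2, 0 °C → rt
Reagents that add atoms: hydrogen peroxide, OO
Why: Bromine–lithium exchange, borylation and oxidation of the aryl–boron bond replace bromine by hydroxyl at a fixed position, giving the monoprotected resorcinol whose only free ring position lies between the two oxygens.

Step 14
Reactants: 20 methyl (2Z)-3-methyl-5-[(1S,2S)-1,2,3-trimethylcyclohex-3-en-1-yl]pent-2-en-1-yl carbonate; 28 2,3,4-trimethoxy-5-[(triisopropylsilyl)oxy]phenol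
Product: 29 triisopropyl[2,3,4-trimethoxy-5-({(3R)-3-methyl-5-[(1S,2S)-1,2,3-trimethylcyclohex-3-en-1-yl]pent-1-en-3-yl}oxy)phenoxy]silane
Conditions: Pd2(dba)3·CHCl3 (1 mol %), (S,S)-N,N′-(cyclohexane-1,2-diyl)bis[2-(diphenylphosphino)benzamide] (3 mol %), CH2Cl2, rt
Reagents that add atoms: none
Why: In this Tsuji–Trost asymmetric allylic alkylation the carbonate ionises to a π-allylpalladium complex, and the chiral diphosphine pocket should steer the phenoxide to the more substituted terminus and to one enantioface, setting the future chromene C2 as R (sense as assumed above).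

Step 15
Reactants: 29 triisopropyl[2,3,4-trimethoxy-5-({(3R)-3-methyl-5-[(1S,2S)-1,2,3-trimethylcyclohex-3-en-1-yl]pent-1-en-3-yl}oxy)phenoxy]silane
Product: 31 (3R)-3-methyl-3-{2,3,4-trimethoxy-5-[(triisopropylsilyl)oxy]phenoxy}-5-[(1S,2S)-1,2,3-trimethylcyclohex-3-en-1-yl]pentan-1-ol, via alkylborane 30 (not isolated)
Conditions: 9-BBN-H (2 equiv), THF, rt; then NaOH (aq), H2O2, 0 °C
Reagents that add atoms: hydrogen peroxide, OO
Why: Hydroboration–oxidation with 9-BBN is selective for the terminal vinyl group, places oxygen on the end carbon and leaves the ring alkene and all stereocentres untouched.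

Step 16
Reactants: 31 (3R)-3-methyl-3-{2,3,4-trimethoxy-5-[(triisopropylsilyl)oxy]phenoxy}-5-[(1S,2S)-1,2,3-trimethylcyclohex-3-en-1-yl]pentan-1-ol
Product: 32 (3R)-3-methyl-3-{2,3,4-trimethoxy-5-[(triisopropylsilyl)oxy]phenoxy}-5-[(1S,2S)-1,2,3-trimethylcyclohex-3-en-1-yl]pentanal
Conditions: Dess–Martin periodinane, pyridine, CH2Cl2, 0 °C → rt
Reagents that add atoms: none
Why: Buffered Dess–Martin oxidation gives the β-aryloxy aldehyde under non-basic conditions that should avoid β-elimination of the aryloxide.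

Step 17
Reactants: 32 (3R)-3-methyl-3-{2,3,4-trimethoxy-5-[(triisopropylsilyl)oxy]phenoxy}-5-[(1S,2S)-1,2,3-trimethylcyclohex-3-en-1-yl]pentanal
Product: 33 (2R,4RS)-6,7,8-trimethoxy-2-methyl-5-[(triisopropylsilyl)oxy]-2-{2-[(1S,2S)-1,2,3-trimethylcyclohex-3-en-1-yl]ethyl}-3,4-dihydro-2H-chromen-4-ol
Conditions: ZnCl2 (1 M in Et2O, 1.5 equiv), CH2Cl2, −20 °C
Reagents that add atoms: none
Why: In this intramolecular Friedel–Crafts hydroxyalkylation the zinc-activated aldehyde attacks the only free ring position, ortho to the ether oxygen and para to a methoxy group, closing the six-membered pyran ring; the new C4 centre is of no consequence.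

Step 18
Reactants: 33 (2R,4RS)-6,7,8-trimethoxy-2-methyl-5-[(triisopropylsilyl)oxy]-2-{2-[(1S,2S)-1,2,3-trimethylcyclohex-3-en-1-yl]ethyl}-3,4-dihydro-2H-chromen-4-ol
Product: 35 triisopropyl[((2R)-6,7,8-trimethoxy-2-methyl-2-{2-[(1S,2S)-1,2,3-trimethylcyclohex-3-en-1-yl]ethyl}-2H-chromen-5-yl)oxy]silane, via benzylic mesylate 34 (not isolated)
Conditions: MeSO2Cl, Et3N, CH2Cl2, 0 °C → rt
Reagents that add atoms: none
Why: Mesylation of the electron-rich benzylic alcohol should be followed by base-assisted elimination through the oxygen-stabilised benzylic cation, and since C2 is quaternary the alkene can only form between C3 and C4.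

Step 19
Reactants: 35 triisopropyl[((2R)-6,7,8-trimethoxy-2-methyl-2-{2-[(1S,2S)-1,2,3-trimethylcyclohex-3-en-1-yl]ethyl}-2H-chromen-5-yl)oxy]silane
Product: 36 (2R)-6,7,8-trimethoxy-2-methyl-2-{2-[(1S,2S)-1,2,3-trimethylcyclohex-3-en-1-yl]ethyl}-2H-chromen-5-ol
Conditions: Bu4NF, THF, 0 °C
Reagents that add atoms: none
Why: Fluoride cleaves the aryl silyl ether under conditions that should not affect the chromene, the ring alkene or any stereocentre.

**Compound list**

1 | (Z)-2-bromobut-2-ene | C/C=C(/C)Br | starting material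
2 | methyl 5-chloro-5-oxopentanoate | COC(=O)CCCC(Cl)=O | starting material
3 | (E)-but-2-en-2-yllithium (lithium cis to the C3 methyl, geometry of 1 retained) | C/C=C(/C)[Li] | intermediate
4 | (Z)-but-2-en-2-ylzinc chloride (zinc cis to the C3 methyl) | C/C=C(/C)[Zn]Cl | intermediate
5 | methyl (6Z)-6-methyl-5-oxooct-6-enoate | C/C=C(C)\C(=O)CCCC(=O)OC | intermediate
6 | methyl (5S,6Z)-5-hydroxy-6-methyloct-6-enoate | C/C=C(C)\[C@@H](O)CCCC(=O)OC | intermediate
7 | (6S)-6-[(2Z)-but-2-en-2-yl]oxan-2-one | C/C=C(C)\[C@@H]1CCCC(=O)O1 | intermediate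
8 | lithium enolate of 7 | C/C=C(C)\[C@@H]1CCC=C(O[Li])O1 | intermediate
9 | (3RS,6S)-6-[(2Z)-but-2-en-2-yl]-3-methyloxan-2-one | C/C=C(C)\[C@@H]1CCC(C)C(=O)O1 | intermediate
10 | lithium enolate of 9 | C/C=C(C)\[C@@H]1CCC(C)=C(O[Li])O1 | intermediate
11 | (2S)-2-[(2Z)-but-2-en-2-yl]-6-[(tert-butyldimethylsilyl)oxy]-5-methyl-3,4-dihydro-2H-pyran | C/C=C(C)\[C@@H]1CCC(C)=C(O[Si](C)(C)C(C)(C)C)O1 | intermediate
12 | tert-butyldimethylsilyl (1R,2R)-1,2,3-trimethylcyclohex-3-ene-1-carboxylate | CC(C)(C)[Si](C)(C)OC(=O)[C@]1(C)CCC=C(C)[C@H]1C | intermediate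
13 | (1R,2R)-1,2,3-trimethylcyclohex-3-ene-1-carboxylic acid (cis-1,2-dimethyl) | OC(=O)[C@]1(C)CCC=C(C)[C@H]1C | intermediate
14 | [(1R,2R)-1,2,3-trimethylcyclohex-3-en-1-yl]methanol | OC[C@]1(C)CCC=C(C)[C@H]1C | intermediate
15 | (1R,2R)-1,2,3-trimethylcyclohex-3-ene-1-carbaldehyde | O=C[C@]1(C)CCC=C(C)[C@H]1C | intermediate
16 | (3R,4S)-4-ethenyl-2,3,4-trimethylcyclohex-1-ene | C=C[C@]1(C)CCC=C(C)[C@H]1C | intermediate
17 | (Z)-3-iodobut-2-en-1-ol | C/C(I)=C/CO | starting material
18 | 9-{2-[(1R,2S)-1,2,3-trimethylcyclohex-3-en-1-yl]ethyl}-9-borabicyclo[3.3.1]nonane | B1(CC[C@]2(C)CCC=C(C)[C@H]2C)C3CCCC1CCC3 | intermediate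
19 | (2Z)-3-methyl-5-[(1S,2S)-1,2,3-trimethylcyclohex-3-en-1-yl]pent-2-en-1-ol | OC/C=C(C)\CC[C@]1(C)CCC=C(C)[C@H]1C | intermediate
20 | methyl (2Z)-3-methyl-5-[(1S,2S)-1,2,3-trimethylcyclohex-3-en-1-yl]pent-2-en-1-yl carbonate | COC(=O)OC/C=C(C)\CC[C@]1(C)CCC=C(C)[C@H]1C | intermediate
21 | 2,3,4-trimethoxybenzaldehyde | COc1ccc(C=O)c(OC)c1OC | starting material
22 | 5-bromo-2,3,4-trimethoxybenzaldehyde | COc1c(Br)cc(C=O)c(OC)c1OC | intermediate
23 | 5-bromo-2,3,4-trimethoxyphenyl formate | COc1c(Br)cc(OC=O)c(OC)c1OC | intermediate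
24 | 5-bromo-2,3,4-trimethoxyphenol | COc1c(Br)cc(O)c(OC)c1OC | intermediate
25 | (5-bromo-2,3,4-trimethoxyphenoxy)triisopropylsilane | COc1c(Br)cc(O[Si](C(C)C)(C(C)C)C(C)C)c(OC)c1OC | intermediate
26 | {2,3,4-trimethoxy-5-[(triisopropylsilyl)oxy]phenyl}lithium | COc1c([Li])cc(O[Si](C(C)C)(C(C)C)C(C)C)c(OC)c1OC | intermediate
27 | dimethyl {2,3,4-trimethoxy-5-[(triisopropylsilyl)oxy]phenyl}boronate | COc1c(B(OC)OC)cc(O[Si](C(C)C)(C(C)C)C(C)C)c(OC)c1OC | intermediate
28 | 2,3,4-trimethoxy-5-[(triisopropylsilyl)oxy]phenol | COc1c(O)cc(O[Si](C(C)C)(C(C)C)C(C)C)c(OC)c1OC | intermediate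
29 | triisopropyl[2,3,4-trimethoxy-5-({(3R)-3-methyl-5-[(1S,2S)-1,2,3-trimethylcyclohex-3-en-1-yl]pent-1-en-3-yl}oxy)phenoxy]silane | COc1c(O[C@](C)(CC[C@]2(C)CCC=C(C)[C@H]2C)C=C)cc(O[Si](C(C)C)(C(C)C)C(C)C)c(OC)c1OC | intermediate
30 | B-alkyl-9-BBN adduct of 29, boron on the terminal carbon (formally 3S because boron ranks below carbon; spatial arrangement unchanged) | COc1c(O[C@](C)(CC[C@]2(C)CCC=C(C)[C@H]2C)CCB2C3CCCC2CCC3)cc(O[Si](C(C)C)(C(C)C)C(C)C)c(OC)c1OC | intermediate
31 | (3R)-3-methyl-3-{2,3,4-trimethoxy-5-[(triisopropylsilyl)oxy]phenoxy}-5-[(1S,2S)-1,2,3-trimethylcyclohex-3-en-1-yl]pentan-1-ol | COc1c(O[C@](C)(CC[C@]2(C)CCC=C(C)[C@H]2C)CCO)cc(O[Si](C(C)C)(C(C)C)C(C)C)c(OC)c1OC | intermediate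
32 | (3R)-3-methyl-3-{2,3,4-trimethoxy-5-[(triisopropylsilyl)oxy]phenoxy}-5-[(1S,2S)-1,2,3-trimethylcyclohex-3-en-1-yl]pentanal | COc1c(O[C@](C)(CC[C@]2(C)CCC=C(C)[C@H]2C)CC=O)cc(O[Si](C(C)C)(C(C)C)C(C)C)c(OC)c1OC | intermediate
33 | (2R,4RS)-6,7,8-trimethoxy-2-methyl-5-[(triisopropylsilyl)oxy]-2-{2-[(1S,2S)-1,2,3-trimethylcyclohex-3-en-1-yl]ethyl}-3,4-dihydro-2H-chromen-4-ol | COc1c(O[Si](C(C)C)(C(C)C)C(C)C)c2c(c(OC)c1OC)O[C@](C)(CC[C@]1(C)CCC=C(C)[C@H]1C)CC2O | intermediate
34 | 4-methanesulfonate of 33 | COc1c(O[Si](C(C)C)(C(C)C)C(C)C)c2c(c(OC)c1OC)O[C@](C)(CC[C@]1(C)CCC=C(C)[C@H]1C)CC2OS(C)(=O)=O | intermediate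
35 | triisopropyl[((2R)-6,7,8-trimethoxy-2-methyl-2-{2-[(1S,2S)-1,2,3-trimethylcyclohex-3-en-1-yl]ethyl}-2H-chromen-5-yl)oxy]silane | COc1c(O[Si](C(C)C)(C(C)C)C(C)C)c2c(c(OC)c1OC)O[C@](C)(CC[C@]1(C)CCC=C(C)[C@H]1C)C=C2 | intermediate
36 | (2R)-6,7,8-trimethoxy-2-methyl-2-{2-[(1S,2S)-1,2,3-trimethylcyclohex-3-en-1-yl]ethyl}-2H-chromen-5-ol | COc1c(O)c2c(c(OC)c1OC)O[C@](C)(CC[C@]1(C)CCC=C(C)[C@H]1C)C=C2 | target

**Step count and risk**

Total step count: 19. Longest linear sequence: 15 steps (steps 1–9, then 14–19); the arene branch (steps 10–13) joins at step 14.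

Steps most likely to fail:

1. Step 4 (key step). The [3,3] shift must pass through a crowded boat in which a methyl group points inwards while a quaternary centre forms, so rearrangement may be outrun by decomposition of the ketene acetal (C-silylation, hydrolysis back to the lactone, elimination).

2. Step 14. The phenoxide may attack the unsubstituted allyl terminus and give the linear ether, or facial discrimination at the tertiary terminus may be low or opposite to the assumed sense. The fallback sets out from allylic alcohol 19, which is oxidised with MnO2 to (2Z)-3-methyl-5-[(1S,2S)-1,2,3-trimethylcyclohex-3-en-1-yl]pent-2-enal F1. Condensation of F1 with phenol 28 (ethylenediammonium diacetate, PhMe, 110 °C) proceeds by ortho-alkylation, dehydration to the ortho-quinone methide and oxa-6π electrocyclisation. It should give the silyl-protected chromene without control at C2, as a mixture of 35 and its (2S) epimer F2. These are diastereomers and are separated by preparative HPLC. The fallback comes back at 35 and replaces steps 9 and 14–18.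

3. Step 17. The β-aryloxy aldehyde may lose the aryloxide by β-elimination faster than it cyclises, and re-addition or condensation of the fragments would erode the C2 configuration; self-condensation of the aldehyde is also possible. The fallback sets out from alcohol 31, which is oxidised (TEMPO cat., PhI(OAc)2, MeCN–H2O) to (3R)-3-methyl-3-{2,3,4-trimethoxy-5-[(triisopropylsilyl)oxy]phenoxy}-5-[(1S,2S)-1,2,3-trimethylcyclohex-3-en-1-yl]pentanoic acid F3, which cannot eliminate as easily. Friedel–Crafts acylation ((CF3CO)2O, CH2Cl2, 0 °C) closes the ring to the (2R)-chroman-4-one F4. Reduction with NaBH4 in MeOH then gives chroman-4-ol 33, where the fallback comes back.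

**Further compounds**

F1 | step 14 | (2Z)-3-methyl-5-[(1S,2S)-1,2,3-trimethylcyclohex-3-en-1-yl]pent-2-enal | O=C/C=C(C)\CC[C@]1(C)CCC=C(C)[C@H]1C
F2 | step 14 | (2S) epimer of 35 | COc1c(O[Si](C(C)C)(C(C)C)C(C)C)c2c(c(OC)c1OC)O[C@@](C)(CC[C@]1(C)CCC=C(C)[C@H]1C)C=C2
F3 | step 17 | (3R)-3-methyl-3-{2,3,4-trimethoxy-5-[(triisopropylsilyl)oxy]phenoxy}-5-[(1S,2S)-1,2,3-trimethylcyclohex-3-en-1-yl]pentanoic acid | COc1c(O[C@](C)(CC[C@]2(C)CCC=C(C)[C@H]2C)CC(O)=O)cc(O[Si](C(C)C)(C(C)C)C(C)C)c(OC)c1OC
F4 | step 17 | (2R)-6,7,8-trimethoxy-2-methyl-5-[(triisopropylsilyl)oxy]-2-{2-[(1S,2S)-1,2,3-trimethylcyclohex-3-en-1-yl]ethyl}-2,3-dihydro-4H-chromen-4-one | COc1c(O[Si](C(C)C)(C(C)C)C(C)C)c2c(c(OC)c1OC)O[C@](C)(CC[C@]1(C)CCC=C(C)[C@H]1C)CC2=O
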